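## Structural features

Phlorofucofuroeckol A (21) is a flat, fully aromatic pentacycle without any stereocentre. Ring A, a benzene with five oxygens, is fused through a 1,4-dioxin to ring B, and ring B is fused through a furan to ring C. Ring A (at a1) and ring C (at c2) each carry a 3,5-dihydroxyphenoxy group, called ring D and ring E here, so the thirty carbons are joined by five bridging oxygens and one biaryl bond (b5–c6). The other nine oxygens are free phenols; the molecule is therefore very electron-rich, is oxidised by air (fastest in base), and its phloroglucinol-type rings are easily attacked by electrophiles. For that reason every hydroxyl is best carried as a methyl ether to the last step, and the diaryl ethers, which resist boron halides, are made early. The real difficulty is regiochemistry on two nearly symmetric rings. In ring B, b3 and b5 both flank the furan oxygen at b4 and differ only in their neighbours (the b2 oxygen against the dioxin oxygen at b6). In ring C, the furan oxygen must sit on c1, next to the aryloxy-bearing c2, and not on c5. The key step uses the para relation of the b1 and b4 oxygens: ring B enters as a 1,4-benzoquinone whose b5 accepts c6, whose b4 oxygen closes the furan onto c1, and whose b1 oxygen is released as the phenol that later closes the dioxin. It also uses the mirror symmetry of a ring C unit with free hydroxyls at c1 and c3 and a blocked c5.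

## Logic of the disconnections

21 to 20: the eight O–H bonds at a2, a4, b2, c5 and on rings D and E are traced back to O–CH3 bonds. This turns an air-sensitive nonaphenol into a stable ether that can be chromatographed. The forward step must cleave eight aryl methyl ethers and leave the five bridging C–O–C links intact.

20 to 19: the dioxin bond between the b1 oxygen and ring A carbon a6 is cut. The other dioxin bond (b6–O–a5) stays, so the forward reaction is an intramolecular six-membered closure. This removes one ring, and it requires a free b1 hydroxyl and a bromine at a6, both hindered.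

19 to 17 and 8: the biaryl bond b5–c6 and the furan bond O(b4)–c1 are cut together. This divides the molecule into two halves of similar size, and the b1 hydroxyl needed in the previous paragraph appears without a separate step. The forward step demands attack at b5 and not b3, and furan closure at c1 and not c5; the second demand is met by the c5 methyl ether of 8.

17 to 14 and 16: the vinylic C–O bond at b6 is cut. A phenoxide and a halo-quinone are the natural partners, and a bromide leaving group makes the substitution irreversible. The demand is ipso substitution without redox chemistry between an electron-rich phenoxide and a quinone.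

16 to 15: the C=O at b4 is traced to a C–H para to a phenol. This leads to a commercial phenol in one oxidation. The demand is para-selective oxidation, secured by the two substituted ortho positions.

14 to 13: the C–Br bond at a6 is cut. Bromine is introduced last on ring A so that it never meets a copper catalyst before step 11. The demand is bromination ortho to the phenol in the presence of the more electron-rich ring D.

13 to 11: the phenolic C–O bond at a5 is traced to an aryl–CHO bond. The aldehyde carbon is excised by oxygen insertion, which leads back to a cheap benzaldehyde. The demand is aryl migration, assured by the ortho and para methoxy groups.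

11 to 9 and 10: the diaryl ether bond between a1 and the ring D oxygen is cut. Both pieces are commercial. The demand is a copper-mediated C–O coupling that tolerates an aldehyde.

8 to 7: the two O–H bonds at c1 and c3 are traced to acetal ethers. These allow the metalation and the coupling below. The demand is acid cleavage without C-alkylation of the ring.

7 to 5 and 6: the diaryl ether bond between the c2 oxygen and ring E is cut, with the oxygen on the ring C piece. The hindered partner is thus the nucleophile and the unhindered one the halide. The demand is coupling of a 2,6-disubstituted phenol.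

5 to 2: the C–O bond at c2 is traced to a C–H bond between the two acetal ethers. This is the only position flanked by two strong directing groups. The demand is lithiation there and not next to the methoxy group.

2 to 1: the two O–CH2 bonds are cut, leading to a commercial symmetric diol.

## Other disconnections considered

Alternative 1: The carbocycles of rings D and E are cut away, six C–C bonds in all. In the forward sense the bis(ethynyl ether) A1 of the methylated pentacyclic core would be heated with 3-ethoxycyclobutenone A2. Each ynol ether would then pass through 4π opening of A2 to a vinylketene, [2+2] addition, a second 4π opening, 6π closure and tautomerisation to a 3-ethoxy-5-hydroxyphenyl ether, giving A3.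
- In favour: the cascade is purely thermal and neutral, needs no metal, and builds the 1,3,5-oxygen pattern by mechanism. On mildness it is better than the two Ullmann couplings (steps 3 and 5) that it would replace, and on regiocontrol of rings D and E it is the equal of the chosen plan.
- Against: it does not touch the fused A–B–C core, which is where the difficulty lies, and that core must be finished first with two hydroxyls left free. Each of those must then be turned into an ynol ether with strong base on an advanced intermediate, and aryl ynol ethers are weaker ketenophiles than alkyl ones.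
- Comparison: rings D and E cost nothing in the chosen plan because 6 and 10 are bought. Alternative 1 therefore adds at least four late, linear operations without removing any risk of the core, and is clearly worse in step economy.

Alternative 2: The bond c4–c5 of ring C is cut. In the forward sense the benzofuran keto ester A4 (ester on furan C-3, 1-aryloxy-2-oxopropyl chain on furan C-2, with rings A, B and D and the dioxin already in place) would be treated with base. The methyl ketone enolate would acylate on the ester, and the resulting cyclic 1,3-dione would enolise to the resorcinol A5.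
- In favour: the furan oxygen and the aryloxy group are in place before ring C exists, so neither the b3/b5 question nor the c1/c5 question arises. On regiocontrol this is better than the chosen plan. Aromatisation drives the condensation, and A5 needs only one further step, one fewer than 19.
- Against: A4 is a tetracyclic intermediate that needs the dioxin and ring A assembled without the phenol/bromide pairing that the quinone route provides. Its most acidic hydrogen is the one between ketone, furan and aryloxy group, so the required methyl enolate is the minor one. The route is also linear.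
- Comparison: the regiochemical safety is bought with a much longer and less convergent approach to A4.

Alternative 3: The same two bonds as in the chosen plan (b5–c6 and b4–O) are cut, but ring B is carried as 5-methoxycyclohexane-1,3-dione A6. In the forward sense CuI with L-proline would arylate C-2 of A6 with the ring C iodophenol A7, and the phenol oxygen would condense onto a dione carbonyl to give the dihydrodibenzofuranone A8 (racemic; the stereocentre is lost later).
- In favour: A6 is symmetric, so the b3/b5 question disappears, and A7 has a single free hydroxyl, so the furan can close only one way. On regiocontrol of the key step this is better than the chosen plan, and the domino reaction is catalytic and of a known type.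
- Against: ring B is at the wrong oxidation level. It still needs oxygenation at C-2 (the later b1) and dehydrogenation, and the C-3 methoxy group is β to the ketone and prone to elimination. Two C–O bonds to ring A must then be made with no built-in control over which oxygen meets which carbon. A7 also requires a regioselective iodination of an unsymmetrical phloroglucinol ether.
- Comparison: the chosen plan delivers ring B aromatic with the b1 phenol placed beside the ring A bromide, and reaches the target two steps after the key step. After A8 at least six further steps are foreseeable, so Alternative 3 gains certainty in the key step and loses it, and step economy, afterwards.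

Key step: step 10

Remarks on the chemistry:
- Compounds 1, 6, 9, 10 and 15 are assumed to be commercial.
- Ring C enters the key step as the c5 methyl ether 8 and not as a triol. A triol would offer two hydroxyls (c1 and c5) ortho to the new biaryl bond, and so two furan regioisomers.
- The b6 ether of 17 is made from a bromoquinone. Exchange of a quinone methoxy group by a phenol would be uphill, because the entering aryloxide is the better leaving group.

## Route

Step 1
Reactants: 1 5-methoxybenzene-1,3-diol
Product: 2 1-methoxy-3,5-bis(methoxymethoxy)benzene
Conditions: NaH, MOMCl, DMF, 0 °C to rt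
Reagents that add atoms: chloromethyl methyl ether, COCCl
Why: O-alkylation of the two equivalent phenoxides with a reactive α-chloro ether (Williamson type); the acetal ethers are stable to base and later direct the lithiation.

Step 2
Reactants: 2 1-methoxy-3,5-bis(methoxymethoxy)benzene
Product: 5 4-methoxy-2,6-bis(methoxymethoxy)phenol, via aryllithium 3 (not isolated), via dimethyl arylboronate 4 (not isolated)
Conditions: n-BuLi, THF, 0 °C; B(OMe)3, −78 °C to rt; 30% H2O2, 0 °C to rt
Reagents that add atoms: n-butyllithium, [Li]CCCC (lithium of 3); trimethyl borate, COB(OC)OC (boron and methoxy groups of 4); hydrogen peroxide, OO (new oxygen of 5)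
Why: Directed ortho-metalation: the carbon between the two methoxymethoxy groups is doubly chelated, and these acetal oxygens direct more strongly than methoxy, so 3 should form there; borylation and peroxide oxidation (aryl shift from boron to oxygen) then give the phenol.

Step 3
Reactants: 5 4-methoxy-2,6-bis(methoxymethoxy)phenol; 6 1-bromo-3,5-dimethoxybenzene
Product: 7 2-(3,5-dimethoxyphenoxy)-5-methoxy-1,3-bis(methoxymethoxy)benzene
Conditions: CuI (10 mol %), picolinic acid (20 mol %), K3PO4, DMSO, 90 °C
Reagents that add atoms: none
Why: Ullmann-type diaryl ether synthesis; the hindered, electron-rich phenoxide is paired with an unhindered aryl bromide, the arrangement under which 2,6-disubstituted phenols are known to couple, and the acetals are inert to K3PO4.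

Step 4
Reactants: 7 2-(3,5-dimethoxyphenoxy)-5-methoxy-1,3-bis(methoxymethoxy)benzene
Product: 8 2-(3,5-dimethoxyphenoxy)-5-methoxybenzene-1,3-diol
Conditions: HCl (cat.), MeOH, 50 °C, argon
Reagents that add atoms: none
Why: Acid-catalysed acetal exchange removes both methoxymethyl groups; methanol traps the oxocarbenium ion as dimethoxymethane, so the electron-rich ring should not be C-alkylated, and the methyl ethers are untouched.

Step 5
Reactants: 9 5-bromo-2,4-dimethoxybenzaldehyde; 10 3,5-dimethoxyphenol
Product: 11 5-(3,5-dimethoxyphenoxy)-2,4-dimethoxybenzaldehyde
Conditions: CuI (10 mol %), N,N-dimethylglycine hydrochloride (30 mol %), Cs2CO3, dioxane, 100 °C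
Reagents that add atoms: none
Why: Ullmann-type C–O coupling of an unhindered phenol with an aryl bromide; the aldehyde cannot enolise and is tolerated by carbonate base.

Step 6
Reactants: 11 5-(3,5-dimethoxyphenoxy)-2,4-dimethoxybenzaldehyde
Product: 13 5-(3,5-dimethoxyphenoxy)-2,4-dimethoxyphenol, via aryl formate 12 (not isolated)
Conditions: mCPBA, CH2Cl2, 0 °C to rt; then K2CO3 (cat.), MeOH, rt
Reagents that add atoms: 3-chloroperoxybenzoic acid, OOC(=O)c1cccc(Cl)c1
Why: Baeyer–Villiger oxidation: the aryl group, activated by ortho and para methoxy groups, migrates to give formate 12, which is methanolysed to the phenol; only a slight excess of peracid is used so that ring D is not hydroxylated.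

Step 7
Reactants: 13 5-(3,5-dimethoxyphenoxy)-2,4-dimethoxyphenol
Product: 14 2-bromo-3-(3,5-dimethoxyphenoxy)-4,6-dimethoxyphenol
Conditions: t-BuNH2, Br2, toluene, −30 °C; then 13, CH2Cl2, −78 °C to rt
Reagents that add atoms: bromine, BrBr
Why: Amine-mediated ortho-bromination of a phenol: N-bromo-tert-butylamine is activated only by the acidic phenol and delivers bromine within the phenol–amine ion pair to the one free ortho position (para carries methoxy); the neutral ether rings are not activated in this basic medium.

Step 8
Reactants: 15 2-bromo-6-methoxyphenol
Product: 16 2-bromo-6-methoxy-1,4-benzoquinone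
Conditions: (KSO3)2NO, KH2PO4 buffer, H2O/acetone, 0 °C to rt
Reagents that add atoms: dipotassium nitrosodisulfonate, [K+].[K+].[O]N(S(=O)(=O)[O-])S(=O)(=O)[O-]
Why: Teuber oxidation: the nitroxyl radical removes the phenolic hydrogen and a second equivalent oxygenates the free para position; both ortho positions are substituted, so only the 1,4-quinone can form.

Step 9
Reactants: 14 2-bromo-3-(3,5-dimethoxyphenoxy)-4,6-dimethoxyphenol; 16 2-bromo-6-methoxy-1,4-benzoquinone
Product: 17 2-[2-bromo-3-(3,5-dimethoxyphenoxy)-4,6-dimethoxyphenoxy]-6-methoxy-1,4-benzoquinone
Conditions: Cs2CO3, MeCN, 0 °C to rt, argon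
Reagents that add atoms: none
Why: Addition–elimination on a haloquinone: the phenoxide adds to the bromine-bearing carbon (a vinylogous acyl bromide) and bromide leaves irreversibly; the methoxy-bearing carbon is less electrophilic and methoxide is the poorer leaving group.

Step 10
Reactants: 17 2-[2-bromo-3-(3,5-dimethoxyphenoxy)-4,6-dimethoxyphenoxy]-6-methoxy-1,4-benzoquinone; 8 2-(3,5-dimethoxyphenoxy)-5-methoxybenzene-1,3-diol
Product: 19 1-[2-bromo-3-(3,5-dimethoxyphenoxy)-4,6-dimethoxyphenoxy]-6-(3,5-dimethoxyphenoxy)-3,9-dimethoxydibenzo[b,d]furan-2,7-diol, via aryl hydroquinone 18 (not isolated)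
Conditions: CF3CO2H, (CF3)2CHOH/CH2Cl2, argon, 0 °C to rt, then 45 °C
Reagents that add atoms: none
Why: Acid activates the b1 carbonyl of 17, so the enone b1(=O)–b6=b5 accepts carbon c6 of 8 (ortho to one free hydroxyl and para to the other; c4 is its mirror image) in a Friedel–Crafts conjugate addition, and tautomerisation gives hydroquinone 18. The b4 hydroxyl of 18 then adds to c1 of the keto tautomer of ring C (5-exo-trig onto the carbonyl), and loss of water rearomatises ring C and closes the furan; the sequence is redox-neutral and leaves b1 as a free phenol. The closest known reaction type is the acid-mediated union of 1,4-benzoquinones with phloroglucinols or resorcinols to give hydroxydibenzofurans, and no stereocentre is formed. Attack at b5 and not b3 is expected because the b6 aryloxy oxygen shares its lone pair with ring A and so donates less to b5 than the b2 methoxy oxygen donates to b3; a Brønsted acid is chosen so that no metal chelate ties up the methoxy lone pair. Furan closure at c1 and not c5 is secured by the substrate, since c5 is a methyl ether with no keto tautomer and c1 carries the only hydroxyl ortho to the new bond. Carbon and not oxygen attack is expected because the ring carbon of 8 is the soft nucleophile under acid. A slight excess of 8 under argon should keep 18 from being oxidised by unreacted 17.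

Step 11
Reactants: 19 1-[2-bromo-3-(3,5-dimethoxyphenoxy)-4,6-dimethoxyphenoxy]-6-(3,5-dimethoxyphenoxy)-3,9-dimethoxydibenzo[b,d]furan-2,7-diol
Product: 20 dioxin-closed octamethyl ether of the target (rings A to E complete; methoxy at a2, a4, b2, c5 and on rings D and E; free hydroxyl at c3)
Conditions: CuI (30 mol %), N,N-dimethylglycine hydrochloride (60 mol %), Cs2CO3, dioxane (0.01 M), 110 °C, argon
Reagents that add atoms: none
Why: Intramolecular Ullmann etherification: the b1 phenoxide sits next to the ring A bromide and closes a six-membered ring, the classical way to dibenzo-1,4-dioxins; the c3 phenoxide cannot reach the bromide, and high dilution disfavours its intermolecular coupling.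

Step 12
Reactants: 20 dioxin-closed octamethyl ether of the target
Product: 21 phlorofucofuroeckol A
Conditions: BBr3 (excess), CH2Cl2, −78 °C to rt; MeOH, then H2O, work-up under argon
Reagents that add atoms: none
Why: Lewis-acid ether cleavage: BBr3 complexes each methoxy oxygen and bromide removes the methyl group by SN2; the diaryl ether, dioxin and furan C–O bonds have no alkyl carbon to attack and should survive.

## Compound list

1 | 5-methoxybenzene-1,3-diol | COc1cc(O)cc(O)c1 | starting material
2 | 1-methoxy-3,5-bis(methoxymethoxy)benzene | COCOc1cc(OC)cc(OCOC)c1 | intermediate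
3 | [4-methoxy-2,6-bis(methoxymethoxy)phenyl]lithium, formed in the flask | [Li]c1c(OCOC)cc(OC)cc1OCOC | intermediate
4 | dimethyl [4-methoxy-2,6-bis(methoxymethoxy)phenyl]boronate, formed in the flask | COB(OC)c1c(OCOC)cc(OC)cc1OCOC | intermediate
5 | 4-methoxy-2,6-bis(methoxymethoxy)phenol | COCOc1cc(OC)cc(OCOC)c1O | intermediate
6 | 1-bromo-3,5-dimethoxybenzene | COc1cc(Br)cc(OC)c1 | starting material
7 | 2-(3,5-dimethoxyphenoxy)-5-methoxy-1,3-bis(methoxymethoxy)benzene | COCOc1cc(OC)cc(OCOC)c1Oc1cc(OC)cc(OC)c1 | intermediate
8 | 2-(3,5-dimethoxyphenoxy)-5-methoxybenzene-1,3-diol | COc1cc(OC)cc(Oc2c(O)cc(OC)cc2O)c1 | intermediate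
9 | 5-bromo-2,4-dimethoxybenzaldehyde | COc1cc(OC)c(Br)cc1C=O | starting material
10 | 3,5-dimethoxyphenol | COc1cc(O)cc(OC)c1 | starting material
11 | 5-(3,5-dimethoxyphenoxy)-2,4-dimethoxybenzaldehyde | COc1cc(OC)c(Oc2cc(OC)cc(OC)c2)cc1C=O | intermediate
12 | 5-(3,5-dimethoxyphenoxy)-2,4-dimethoxyphenyl formate, formed in the flask | COc1cc(OC)c(Oc2cc(OC)cc(OC)c2)cc1OC=O | intermediate
13 | 5-(3,5-dimethoxyphenoxy)-2,4-dimethoxyphenol | COc1cc(OC)c(Oc2cc(OC)cc(OC)c2)cc1O | intermediate
14 | 2-bromo-3-(3,5-dimethoxyphenoxy)-4,6-dimethoxyphenol | COc1cc(OC)c(Oc2cc(OC)cc(OC)c2)c(Br)c1O | intermediate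
15 | 2-bromo-6-methoxyphenol | COc1cccc(Br)c1O | starting material
16 | 2-bromo-6-methoxy-1,4-benzoquinone | COC1=CC(=O)C=C(Br)C1=O | intermediate
17 | 2-[2-bromo-3-(3,5-dimethoxyphenoxy)-4,6-dimethoxyphenoxy]-6-methoxy-1,4-benzoquinone | COC1=CC(=O)C=C(Oc2c(OC)cc(OC)c(Oc3cc(OC)cc(OC)c3)c2Br)C1=O | intermediate
18 | 3-[2-bromo-3-(3,5-dimethoxyphenoxy)-4,6-dimethoxyphenoxy]-2-[3-(3,5-dimethoxyphenoxy)-2,4-dihydroxy-6-methoxyphenyl]-5-methoxybenzene-1,4-diol, formed in the flask | COc1cc(O)c(-c2c(O)c(Oc3cc(OC)cc(OC)c3)c(O)cc2OC)c(Oc2c(OC)cc(OC)c(Oc3cc(OC)cc(OC)c3)c2Br)c1O | intermediate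
19 | 1-[2-bromo-3-(3,5-dimethoxyphenoxy)-4,6-dimethoxyphenoxy]-6-(3,5-dimethoxyphenoxy)-3,9-dimethoxydibenzo[b,d]furan-2,7-diol | COc1cc2oc3c(Oc4cc(OC)cc(OC)c4)c(O)cc(OC)c3c2c(Oc2c(OC)cc(OC)c(Oc3cc(OC)cc(OC)c3)c2Br)c1O | intermediate
20 | dioxin-closed octamethyl ether of phlorofucofuroeckol A (free hydroxyl at c3 only) | COc1cc(OC)cc(Oc2c(OC)cc(OC)c3c2Oc2c(OC)cc4oc5c(Oc6cc(OC)cc(OC)c6)c(O)cc(OC)c5c4c2O3)c1 | intermediate
21 | phlorofucofuroeckol A | Oc1cc(O)cc(Oc2c(O)cc(O)c3c2Oc2c(O)cc4oc5c(Oc6cc(O)cc(O)c6)c(O)cc(O)c5c4c2O3)c1 | target

## Step count and least certain steps

Total step count: 12. Longest linear sequence: 7 steps (9 to 11, 13, 14, 17, 19, 20, 21; the branch from 1 through 2, 5, 7, 8 is equally long).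

Step 10 (key step).
- What may go wrong: attack at b3 in competition with b5, because the twisted, doubly ortho-substituted ring A shields b5 and may outweigh the electronic preference. The nucleophile may also add at b6 with expulsion of the ring A phenoxide. Oxidation of 18 by unreacted 17 would give an aryl quinone that cyclises through the wrong bond.
- Fallback: from 17 and 8, returning at 21. BCl3 (CH2Cl2, −78 to 0 °C) should remove only the methyl group of the vinylogous ester, by chelation to the b1 carbonyl, and give 2-[2-bromo-3-(3,5-dimethoxyphenoxy)-4,6-dimethoxyphenoxy]-6-hydroxy-1,4-benzoquinone F1. In F1, b3 is the nucleophilic carbon of a vinylogous acid and cannot accept a nucleophile. Union with 8 under the same acid should therefore occur at b5 only, through 6-aryloxy-5-arylbenzene-1,2,4-triol F2 (not isolated), to give the dibenzofuran-2,3,7-triol F3. CuI/Cs2CO3 closure, in which only the b1 oxygen can form a six-membered ring, would give the heptamethyl ether F4 with a free b2 hydroxyl, and BBr3 would convert F4 into 21.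

Step 9.
- What may go wrong: conjugate addition of the phenoxide at the ring hydrogen next to bromine followed by loss of HBr (cine substitution), or electron transfer from the electron-rich phenoxide to the bromoquinone.
- Fallback: from 14, returning at 17. 14 is heated with an excess of commercial 2,6-dimethoxy-1,4-benzoquinone and Cs2CO3 in toluene, with the methanol removed continuously over 5 Å molecular sieves. The only productive site is then a methoxy-bearing carbon, the quinone is a weaker oxidant, and the unfavourable exchange equilibrium is pulled by methanol removal. No new compound is formed on this detour (F0).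

Step 7.
- What may go wrong: bromination of ring D, a 1,3,5-trioxygenated ring, in place of the position ortho to the phenol, or oxidation of the para-methoxyphenol to a quinone.
- Fallback: from 13, returning at 14. 13 is converted with NaH and diethylcarbamoyl chloride into 5-(3,5-dimethoxyphenoxy)-2,4-dimethoxyphenyl N,N-diethylcarbamate F5. s-BuLi/TMEDA (THF, −78 °C) should lithiate the only position ortho to the carbamate to give the aryllithium F6 (not isolated), which is quenched with 1,2-dibromotetrachloroethane to the bromo carbamate F7. NaOH in refluxing ethanol then gives 14.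

Step 11.
- What may go wrong: slow oxidative addition at the doubly ortho-substituted C–Br bond, leading to protodebromination, and intermolecular O-arylation through the c3 phenoxide.
- Fallback: from 19, returning at 20. Miyaura borylation (Pd(dppf)Cl2, B2pin2, KOAc, dioxane, 90 °C) would give the pinacol boronate F8 (19 with the boronate in place of bromine). An intramolecular Chan–Lam coupling (Cu(OAc)2, pyridine, 4 Å sieves, air, CH2Cl2, rt, high dilution) would then join the b1 oxygen to a6 at room temperature.

Step 12.
- What may go wrong: incomplete cleavage of the eight ethers, giving mixtures of partial methyl ethers, and air oxidation of the free nonaphenol during isolation.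
- Fallback: from 20, returning at 21. The crude product of the BBr3 treatment is acetylated (Ac2O, pyridine) to phlorofucofuroeckol A nonaacetate F9, which is stable and can be purified on silica. Degassed methanolic HCl then releases 21.

## Further compounds

F1 | step 10 | 2-[2-bromo-3-(3,5-dimethoxyphenoxy)-4,6-dimethoxyphenoxy]-6-hydroxy-1,4-benzoquinone | OC1=CC(=O)C=C(Oc2c(OC)cc(OC)c(Oc3cc(OC)cc(OC)c3)c2Br)C1=O
F2 | step 10 | 6-[2-bromo-3-(3,5-dimethoxyphenoxy)-4,6-dimethoxyphenoxy]-5-[3-(3,5-dimethoxyphenoxy)-2,4-dihydroxy-6-methoxyphenyl]benzene-1,2,4-triol (not isolated) | Oc1cc(O)c(-c2c(O)c(Oc3cc(OC)cc(OC)c3)c(O)cc2OC)c(Oc2c(OC)cc(OC)c(Oc3cc(OC)cc(OC)c3)c2Br)c1O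
F3 | step 10 | 1-[2-bromo-3-(3,5-dimethoxyphenoxy)-4,6-dimethoxyphenoxy]-6-(3,5-dimethoxyphenoxy)-9-methoxydibenzo[b,d]furan-2,3,7-triol | Oc1cc2oc3c(Oc4cc(OC)cc(OC)c4)c(O)cc(OC)c3c2c(Oc2c(OC)cc(OC)c(Oc3cc(OC)cc(OC)c3)c2Br)c1O
F4 | step 10 | dioxin-closed heptamethyl ether of phlorofucofuroeckol A (free hydroxyls at b2 and c3) | COc1cc(OC)cc(Oc2c(OC)cc(OC)c3c2Oc2c(O)cc4oc5c(Oc6cc(OC)cc(OC)c6)c(O)cc(OC)c5c4c2O3)c1
F0 | step 9 | none | none
F5 | step 7 | 5-(3,5-dimethoxyphenoxy)-2,4-dimethoxyphenyl N,N-diethylcarbamate | CCN(CC)C(=O)Oc1cc(Oc2cc(OC)cc(OC)c2)c(OC)cc1OC
F6 | step 7 | [2-(diethylcarbamoyloxy)-6-(3,5-dimethoxyphenoxy)-3,5-dimethoxyphenyl]lithium (not isolated) | CCN(CC)C(=O)Oc1c([Li])c(Oc2cc(OC)cc(OC)c2)c(OC)cc1OC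
F7 | step 7 | 2-bromo-3-(3,5-dimethoxyphenoxy)-4,6-dimethoxyphenyl N,N-diethylcarbamate | CCN(CC)C(=O)Oc1c(Br)c(Oc2cc(OC)cc(OC)c2)c(OC)cc1OC
F8 | step 11 | pinacol boronate corresponding to 19 (boronate at a6 in place of bromine) | COc1cc2oc3c(Oc4cc(OC)cc(OC)c4)c(O)cc(OC)c3c2c(Oc2c(OC)cc(OC)c(Oc3cc(OC)cc(OC)c3)c2B2OC(C)(C)C(C)(C)O2)c1O
F9 | step 12 | phlorofucofuroeckol A nonaacetate | CC(=O)Oc1cc(OC(C)=O)cc(Oc2c(OC(C)=O)cc(OC(C)=O)c3c2Oc2c(OC(C)=O)cc4oc5c(Oc6cc(OC(C)=O)cc(OC(C)=O)c6)c(OC(C)=O)cc(OC(C)=O)c5c4c2O3)c1
A1 | alternative 1 | bis(ethynyl ether) of the hexamethylated pentacyclic core (ethynyloxy at a1 and c2) | C#COc1c(OC)cc(OC)c2c1Oc1c(OC)cc3oc4c(OC#C)c(OC)cc(OC)c4c3c1O2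
A2 | alternative 1 | 3-ethoxycyclobut-2-en-1-one | CCOC1=CC(=O)C1
A3 | alternative 1 | protected target with one free hydroxyl and one ethoxy group on each of rings D and E | CCOc1cc(O)cc(Oc2c(OC)cc(OC)c3c2Oc2c(OC)cc4oc5c(Oc6cc(O)cc(OCC)c6)c(OC)cc(OC)c5c4c2O3)c1
A4 | alternative 2 | benzofuran keto ester: methyl ester on furan C-3 and 1-(3,5-dimethoxyphenoxy)-2-oxopropyl chain on furan C-2, rings A, B, D and dioxin in place (racemic) | COc1cc(OC)cc(Oc2c(OC)cc(OC)c3c2Oc2c(OC)cc4oc(C(Oc5cc(OC)cc(OC)c5)C(C)=O)c(C(=O)OC)c4c2O3)c1
A5 | alternative 2 | protected target with free c3 and c5 hydroxyls | COc1cc(OC)cc(Oc2c(OC)cc(OC)c3c2Oc2c(OC)cc4oc5c(Oc6cc(OC)cc(OC)c6)c(O)cc(O)c5c4c2O3)c1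
A6 | alternative 3 | 5-methoxycyclohexane-1,3-dione | COC1CC(=O)CC(=O)C1
A7 | alternative 3 | 2-(3,5-dimethoxyphenoxy)-6-iodo-3,5-dimethoxyphenol | COc1cc(OC)cc(Oc2c(O)c(I)c(OC)cc2OC)c1
A8 | alternative 3 | 6-(3,5-dimethoxyphenoxy)-3,7,9-trimethoxy-3,4-dihydrodibenzo[b,d]furan-1(2H)-one (racemic, one enantiomer drawn) | CO[C@H]1CC(=O)c2c(C1)oc1c(Oc3cc(OC)cc(OC)c3)c(OC)cc(OC)c21
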